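**Plan**

Ring numbering used below: C1 ketone, C2=C3 alkene, C4 the carbon with the acetoxy and octenyl groups, C5 the carbon with the heptenoate chain.
Retrosynthesis: first both acetates (C–O); then the bond from ring C5 to the chain CH2 (allyl transfer from an ester oxygen with loss of CO2); then the ring bonds C2=C3 and C4–C5 together, which leaves (4Z)-2-oxodec-4-enal and a 4-phosphoranylidene acetoacetate whose ester alcohol is the heptenoate chain.
Structural feature used: ketone C1 lies between both cut bonds; the enone C1–C2=C3 is the retron of a carbonyl olefination and the β-hydroxy ketone C1–C5–C4–O that of an aldol addition, so C5–C1–C2 is an acetone 1,3-dinucleophile (made unequal by an ester on C5 and phosphorus on C2) and C3–C4 a ketoaldehyde; the fully substituted C4 is the fragment junction.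
Forward: the two fragments of similar size are joined in one flask (Wittig, then amine-catalysed aldol closure of the only ring); the chain then moves from the ester oxygen to C5; desilylation and double acetylation finish.
Stereochemistry: heptenoate C4 (S) from ligand-controlled alkenylzinc addition; ring C4 (R) from the chiral amine catalyst in the ring closure; ring C5 (R) from allylation anti to the octenyl group, also the expected thermodynamic epimer; Z-alkene from Lindlar reduction, E-alkene from syn-hydroboration.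

Key step: step 9

Remark: 2, 4, 5 and 6 are racemic; their carbinol carbon becomes the ketone carbon of 18, so its configuration is immaterial.

**Route**

Step 1
Reactants: 1 hept-1-yne; 2 trimethyl(oxiran-2-ylmethoxy)silane (racemic)
Product: 5 dec-4-yne-1,2-diol (racemic), via hept-1-ynyllithium 3 (not isolated), via 1-(trimethylsilyloxy)dec-4-yn-2-ol 4 (not isolated)
Conditions: n-BuLi, THF, −78 °C; 2, DMPU, −78 °C → rt; then 1 M HCl, MeOH, rt
Reagents that add atoms: none
Why: Lithium acetylides open terminal epoxides at the unsubstituted carbon (SN2), and the labile trimethylsilyl ether falls off in the acidic methanol work-up, so the ten-carbon chain of the ketoaldehyde fragment arises in one step.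

Step 2
Reactants: 5 dec-4-yne-1,2-diol
Product: 6 (4Z)-dec-4-ene-1,2-diol (racemic)
Conditions: H2 (1 atm), Pd/CaCO3 poisoned with Pb(OAc)2 (Lindlar catalyst), quinoline, EtOAc, rt
Reagents that add atoms: none
Why: Lindlar semihydrogenation adds hydrogen syn to the alkyne and stops at the Z-alkene.

Step 3
Reactants: 7 tert-butyldimethyl(prop-2-yn-1-yloxy)silane; 8 methyl 4-oxobutanoate
Product: 11 methyl (4S,5E)-7-[(tert-butyldimethylsilyl)oxy]-4-hydroxyhept-5-enoate, via alkenyl(dicyclohexyl)borane 9 (not isolated), via alkenyl(ethyl)zinc 10 (not isolated)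
Conditions: Cy2BH (from BH3·SMe2, cyclohexene), toluene, 0 °C → rt; Et2Zn, −78 °C; (+)-MIB (4 mol %), 8, −20 → 0 °C; aq NH4Cl
Reagents that add atoms: none
Why: syn-Hydroboration fixes the E-alkene, boron-to-zinc exchange gives the alkenylzinc, and its amino-alcohol-catalysed addition to the aldehyde (catalytic asymmetric alkenylzinc addition) sets the carbinol as S, the ligand enantiomer being the one that directs the alkenyl group to the Re face.

Step 4
Reactants: 11 methyl (4S,5E)-7-[(tert-butyldimethylsilyl)oxy]-4-hydroxyhept-5-enoate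
Product: 12 methyl (4S,5E)-4,7-bis[(tert-butyldimethylsilyl)oxy]hept-5-enoate
Conditions: TBSCl, imidazole, DMF, 0 °C → rt
Reagents that add atoms: tert-butyldimethylsilyl chloride, CC(C)(C)[Si](C)(C)Cl
Why: Standard silylation of the secondary allylic alcohol, done at once so that the 4-hydroxy ester cannot lactonise.

Step 5
Reactants: 12 methyl (4S,5E)-4,7-bis[(tert-butyldimethylsilyl)oxy]hept-5-enoate
Product: 13 methyl (4S,5E)-4-[(tert-butyldimethylsilyl)oxy]-7-hydroxyhept-5-enoate
Conditions: CSA (10 mol %), MeOH/CH2Cl2, −10 °C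
Reagents that add atoms: none
Why: Acid-catalysed methanolysis removes the unhindered primary allylic silyl ether much faster than the secondary one (selective desilylation).

Step 6
Reactants: 13 methyl (4S,5E)-4-[(tert-butyldimethylsilyl)oxy]-7-hydroxyhept-5-enoate; 14 tert-butyl 4-chloro-3-oxobutanoate
Product: 15 methyl (4S,5E)-4-[(tert-butyldimethylsilyl)oxy]-7-[(4-chloro-3-oxobutanoyl)oxy]hept-5-enoate
Conditions: toluene, 110 °C, t-BuOH distilled off
Reagents that add atoms: none
Why: Thermal ester exchange of tert-butyl acetoacetates (transacetoacetylation through an acylketene) acylates the primary alcohol under neutral conditions with loss of volatile tert-butanol.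

Step 7
Reactants: 15 methyl (4S,5E)-4-[(tert-butyldimethylsilyl)oxy]-7-[(4-chloro-3-oxobutanoyl)oxy]hept-5-enoate
Product: 17 methyl (4S,5E)-4-[(tert-butyldimethylsilyl)oxy]-7-{[3-oxo-4-(triphenyl-λ5-phosphanylidene)butanoyl]oxy}hept-5-enoate, via phosphonium chloride 16 (not isolated)
Conditions: PPh3, THF, 50 °C; then aq Na2CO3, CH2Cl2, rt
Reagents that add atoms: triphenylphosphine, c1ccc(cc1)P(c1ccccc1)c1ccccc1
Why: SN2 displacement of the α-chloro ketone by PPh3 and deprotonation of the acidic phosphonium methylene by carbonate give the stabilised keto-ylide, the usual route to 4-phosphoranylidene acetoacetates.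

Step 8
Reactants: 6 (4Z)-dec-4-ene-1,2-diol
Product: 18 (4Z)-2-oxodec-4-enal
Conditions: IBX, DMSO, rt; extraction, used at once
Reagents that add atoms: none
Why: IBX oxidises 1,2-diols to 1,2-dicarbonyl compounds without C–C cleavage under neutral conditions, which spares the skipped Z-alkene.

Step 9
Reactants: 18 (4Z)-2-oxodec-4-enal; 17 methyl (4S,5E)-4-[(tert-butyldimethylsilyl)oxy]-7-{[3-oxo-4-(triphenyl-λ5-phosphanylidene)butanoyl]oxy}hept-5-enoate
Product: 20 (2E,4S)-4-[(tert-butyldimethylsilyl)oxy]-7-methoxy-7-oxohept-2-en-1-yl (2R)-2-hydroxy-2-[(2Z)-oct-2-en-1-yl]-5-oxocyclopent-3-ene-1-carboxylate (both epimers at the ester-bearing carbon), via ene-dione ester 19 (not isolated)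
Conditions: CH2Cl2, 0 °C → rt; then β-isocupreidine or α-isocupreine (20 mol %, whichever delivers R at ring C4), rt
Reagents that add atoms: none
Why: Proposed new method: the stabilised keto-ylide 17 olefinates only the aldehyde of 18 (Wittig reaction, no base present) and so forms C2=C3 in ene-dione 19; the bridgehead nitrogen of the catalyst then adds reversibly to C3 of 19, which makes the C2–C3 bond rotatable, the 1,3-dicarbonyl enol at C5 adds to the C4 ketone, and E1cB loss of the amine restores the ring enone. The closest known reaction types are the Wittig reaction of acylmethylene phosphoranes with glyoxals, the base-induced aldol closure of cis-ene-1,4-diones to 4-hydroxycyclopent-2-enones and Morita–Baylis–Hillman-type nucleophilic catalysis by such cinchona amines; their merger in one flask and the asymmetric closure have not been shown. The single ring closes by a 5-(enolendo)-exo-trig aldol addition at the stage of the saturated amine adduct, so the E geometry of 19 is no obstacle. Ring C4 is set by the catalyst, whose ammonium centre on the neighbouring C3 and whose phenol hydrogen bond to the C4 carbonyl are expected to leave one face open; of the two pseudoenantiomers, the one that turns out to give the drawn configuration is taken, and ring C5 is left uncontrolled because it becomes an enolate in step 10. The step needs aldehyde-over-ketone selectivity (secured by the stabilised ylide), closure from C5 and not from the allylic CH2 of the octenyl chain (only the 1,3-dicarbonyl C5–H is acidic enough for the weak amine base), and an intact skipped Z-alkene (no strong base or acid).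

Step 10
Reactants: 20 (2E,4S)-4-[(tert-butyldimethylsilyl)oxy]-7-methoxy-7-oxohept-2-en-1-yl (2R)-2-hydroxy-2-[(2Z)-oct-2-en-1-yl]-5-oxocyclopent-3-ene-1-carboxylate
Product: 21 methyl (4S,5E)-4-[(tert-butyldimethylsilyl)oxy]-7-{(1R,2R)-2-hydroxy-2-[(2Z)-oct-2-en-1-yl]-5-oxocyclopent-3-en-1-yl}hept-5-enoate
Conditions: Pd(PPh3)4 (5 mol %), THF, 0 °C → rt
Reagents that add atoms: none
Why: Zerovalent palladium ionises the allyl β-keto ester, the carboxylate loses CO2 and the enolate is allylated at the less hindered allyl terminus (Tsuji decarboxylative allylation), which moves the chain from oxygen to ring C5 with the E-alkene intact; attack anti to the octenyl group gives the 5R epimer, which is also expected at equilibrium because C5–H is enolisable.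

Step 11
Reactants: 21 methyl (4S,5E)-4-[(tert-butyldimethylsilyl)oxy]-7-{(1R,2R)-2-hydroxy-2-[(2Z)-oct-2-en-1-yl]-5-oxocyclopent-3-en-1-yl}hept-5-enoate
Product: 22 methyl (4S,5E)-4-hydroxy-7-{(1R,2R)-2-hydroxy-2-[(2Z)-oct-2-en-1-yl]-5-oxocyclopent-3-en-1-yl}hept-5-enoate
Conditions: HF·pyridine, pyridine, THF, 0 °C → rt
Reagents that add atoms: none
Why: Buffered HF·pyridine cleaves the secondary silyl ether without base, so the β-hydroxy enone is not exposed to retro-aldol conditions.

Step 12
Reactants: 22 methyl (4S,5E)-4-hydroxy-7-{(1R,2R)-2-hydroxy-2-[(2Z)-oct-2-en-1-yl]-5-oxocyclopent-3-en-1-yl}hept-5-enoate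
Product: 23 methyl (4S,5E)-4-acetoxy-7-{(1R,2R)-2-acetoxy-2-[(2Z)-oct-2-en-1-yl]-5-oxocyclopent-3-en-1-yl}hept-5-enoate (target)
Conditions: Ac2O, Sc(OTf)3 (2 mol %), MeCN, −20 °C
Reagents that add atoms: acetic anhydride, CC(=O)OC(C)=O
Why: Sc(OTf)3-catalysed acylation with Ac2O esterifies hindered tertiary alcohols at low temperature without base, which acetylates both hydroxyls and avoids base-induced β-elimination of the ring acetate.

**Compound list**

1 | hept-1-yne | CCCCCC#C | starting material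
2 | trimethyl(oxiran-2-ylmethoxy)silane (racemic) | C[Si](C)(C)OCC1CO1 | starting material
3 | hept-1-yn-1-yllithium | [Li]C#CCCCCC | intermediate
4 | 1-(trimethylsilyloxy)dec-4-yn-2-ol (racemic) | CCCCCC#CCC(O)CO[Si](C)(C)C | intermediate
5 | dec-4-yne-1,2-diol (racemic) | CCCCCC#CCC(O)CO | intermediate
6 | (4Z)-dec-4-ene-1,2-diol (racemic) | CCCCC/C=C\CC(O)CO | intermediate
7 | tert-butyldimethyl(prop-2-yn-1-yloxy)silane | C#CCO[Si](C)(C)C(C)(C)C | starting material
8 | methyl 4-oxobutanoate | COC(=O)CCC=O | starting material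
9 | [(1E)-3-[(tert-butyldimethylsilyl)oxy]prop-1-en-1-yl]dicyclohexylborane | CC(C)(C)[Si](C)(C)OC/C=C/B(C1CCCCC1)C1CCCCC1 | intermediate
10 | [(1E)-3-[(tert-butyldimethylsilyl)oxy]prop-1-en-1-yl](ethyl)zinc | CC[Zn]/C=C/CO[Si](C)(C)C(C)(C)C | intermediate
11 | methyl (4S,5E)-7-[(tert-butyldimethylsilyl)oxy]-4-hydroxyhept-5-enoate | CC(C)(C)[Si](C)(C)OC/C=C/[C@H](CCC(=O)OC)O | intermediate
12 | methyl (4S,5E)-4,7-bis[(tert-butyldimethylsilyl)oxy]hept-5-enoate | CC(C)(C)[Si](C)(C)OC/C=C/[C@H](CCC(=O)OC)O[Si](C)(C)C(C)(C)C | intermediate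
13 | methyl (4S,5E)-4-[(tert-butyldimethylsilyl)oxy]-7-hydroxyhept-5-enoate | OC/C=C/[C@H](CCC(=O)OC)O[Si](C)(C)C(C)(C)C | intermediate
14 | tert-butyl 4-chloro-3-oxobutanoate | CC(C)(C)OC(=O)CC(=O)CCl | starting material
15 | methyl (4S,5E)-4-[(tert-butyldimethylsilyl)oxy]-7-[(4-chloro-3-oxobutanoyl)oxy]hept-5-enoate | ClCC(=O)CC(=O)OC/C=C/[C@H](CCC(=O)OC)O[Si](C)(C)C(C)(C)C | intermediate
16 | {4-[(2E,4S)-4-[(tert-butyldimethylsilyl)oxy]-7-methoxy-7-oxohept-2-en-1-yl]oxy-2,4-dioxobutyl}triphenylphosphonium chloride | [Cl-].O=C(C[P+](c1ccccc1)(c1ccccc1)c1ccccc1)CC(=O)OC/C=C/[C@H](CCC(=O)OC)O[Si](C)(C)C(C)(C)C | intermediate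
17 | methyl (4S,5E)-4-[(tert-butyldimethylsilyl)oxy]-7-{[3-oxo-4-(triphenyl-λ5-phosphanylidene)butanoyl]oxy}hept-5-enoate | O=C(C=P(c1ccccc1)(c1ccccc1)c1ccccc1)CC(=O)OC/C=C/[C@H](CCC(=O)OC)O[Si](C)(C)C(C)(C)C | intermediate
18 | (4Z)-2-oxodec-4-enal | CCCCC/C=C\CC(=O)C=O | intermediate
19 | methyl (4S,5E)-4-[(tert-butyldimethylsilyl)oxy]-7-{[(4E,8Z)-3,6-dioxotetradeca-4,8-dienoyl]oxy}hept-5-enoate | CCCCC/C=C\CC(=O)/C=C/C(=O)CC(=O)OC/C=C/[C@H](CCC(=O)OC)O[Si](C)(C)C(C)(C)C | intermediate
20 | (2E,4S)-4-[(tert-butyldimethylsilyl)oxy]-7-methoxy-7-oxohept-2-en-1-yl (2R)-2-hydroxy-2-[(2Z)-oct-2-en-1-yl]-5-oxocyclopent-3-ene-1-carboxylate (both C1 epimers) | CCCCC/C=C\C[C@@]1(O)C=CC(=O)C1C(=O)OC/C=C/[C@H](CCC(=O)OC)O[Si](C)(C)C(C)(C)C | intermediate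
21 | methyl (4S,5E)-4-[(tert-butyldimethylsilyl)oxy]-7-{(1R,2R)-2-hydroxy-2-[(2Z)-oct-2-en-1-yl]-5-oxocyclopent-3-en-1-yl}hept-5-enoate | CCCCC/C=C\C[C@@]1(O)C=CC(=O)[C@@H]1C/C=C/[C@H](CCC(=O)OC)O[Si](C)(C)C(C)(C)C | intermediate
22 | methyl (4S,5E)-4-hydroxy-7-{(1R,2R)-2-hydroxy-2-[(2Z)-oct-2-en-1-yl]-5-oxocyclopent-3-en-1-yl}hept-5-enoate | CCCCC/C=C\C[C@@]1(O)C=CC(=O)[C@@H]1C/C=C/[C@H](CCC(=O)OC)O | intermediate
23 | methyl (4S,5E)-4-acetoxy-7-{(1R,2R)-2-acetoxy-2-[(2Z)-oct-2-en-1-yl]-5-oxocyclopent-3-en-1-yl}hept-5-enoate | CCCCC/C=C\C[C@@]1(OC(C)=O)C=CC(=O)[C@@H]1C/C=C/[C@H](CCC(=O)OC)OC(C)=O | target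

**Step count and risks**

Total: 12 steps. Longest linear sequence: 9 steps (steps 3–7 and 9–12, from 7 and 8).

Step 9 (the one step beyond known chemistry). What may go wrong: poor facial selectivity in the amine-bound aldol closure, slow conjugate addition of the tertiary amine to the disubstituted ene-dione, or loss of enantiomeric purity through retro-aldol opening and reclosure. Fallback with known chemistry, setting out from 13 and coming back at 21: the configuration of the ring carbinol is relayed from a bought stereocentre instead of a catalyst. (4R)-4-[(tert-Butyldimethylsilyl)oxy]cyclopent-2-en-1-one F1 (commercial) takes up (Z)-oct-2-enylbarium chloride at the carbonyl group, anti to the silyloxy group, to give (1S,4R)-4-[(tert-butyldimethylsilyl)oxy]-1-[(2Z)-oct-2-en-1-yl]cyclopent-2-en-1-ol F2. The barium reagent is made from (Z)-1-chlorooct-2-ene and activated barium (BaI2, Li, biphenyl); such allylbarium reagents add through their α-carbon with retention of the Z geometry. Bu4NF gives (1S,4R)-1-[(2Z)-oct-2-en-1-yl]cyclopent-2-ene-1,4-diol F3, and MnO2 oxidises only the secondary allylic alcohol to (4S)-4-hydroxy-4-[(2Z)-oct-2-en-1-yl]cyclopent-2-en-1-one F4, in which the relay centre has become the ketone. Me3SiCl/imidazole gives (4S)-4-[(2Z)-oct-2-en-1-yl]-4-[(trimethylsilyl)oxy]cyclopent-2-en-1-one F5. Alcohol 13 is converted by CBr4/PPh3 into methyl (4S,5E)-7-bromo-4-[(tert-butyldimethylsilyl)oxy]hept-5-enoate F6. The lithium enolate of F5 (LiN(i-Pr)2, THF/DMPU, −78 °C) is alkylated by F6 at the saturated α-carbon, trans to the octenyl group, to give methyl (4S,5E)-4-[(tert-butyldimethylsilyl)oxy]-7-{(1R,2R)-2-[(2Z)-oct-2-en-1-yl]-5-oxo-2-[(trimethylsilyl)oxy]cyclopent-3-en-1-yl}hept-5-enoate F7. Citric acid in methanol removes the trimethylsilyl group and gives 21.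

Step 10. What may go wrong: proton quench of the palladium enolate, double allylation through enolate exchange between molecules, or allylation on the wrong face. Fallback, setting out from 14, 18 and 13 and coming back at 21: the allyl group is delivered between two molecules to a carbon that keeps its ester, so that a quaternary 1,3-dicarbonyl carbon is formed first. Ester 14 is converted (PPh3; then Na2CO3) into tert-butyl 3-oxo-4-(triphenyl-λ5-phosphanylidene)butanoate F8, which with 18 under the conditions of step 9 gives tert-butyl (2R)-2-hydroxy-2-[(2Z)-oct-2-en-1-yl]-5-oxocyclopent-3-ene-1-carboxylate F9. Alcohol 13 and methyl chloroformate/pyridine give methyl (4S,5E)-4-[(tert-butyldimethylsilyl)oxy]-7-[(methoxycarbonyl)oxy]hept-5-enoate F10. Pd(PPh3)4 joins F9 and F10 (Tsuji–Trost allylation under neutral conditions) to tert-butyl (2R)-1-[(2E,4S)-4-[(tert-butyldimethylsilyl)oxy]-7-methoxy-7-oxohept-2-en-1-yl]-2-hydroxy-2-[(2Z)-oct-2-en-1-yl]-5-oxocyclopent-3-ene-1-carboxylate F11, which has no acidic hydrogen left between the carbonyl groups. Me3SiOTf/2,6-lutidine cleaves the tert-butyl ester without touching the silyl ether, and (2R)-1-[(2E,4S)-4-[(tert-butyldimethylsilyl)oxy]-7-methoxy-7-oxohept-2-en-1-yl]-2-hydroxy-2-[(2Z)-oct-2-en-1-yl]-5-oxocyclopent-3-ene-1-carboxylic acid F12 loses CO2 on aqueous work-up to give 21, the C5 epimer being fixed on protonation of the enol.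

Step 8. What may go wrong: migration of the skipped Z double bond into conjugation with the 1,2-dicarbonyl unit, and hydrate or oligomer formation of the ketoaldehyde before it is used. Fallback, setting out from 6 and 17 and coming back at 19: the ketone is made only after the C2=C3 bond, so that no ketoaldehyde is handled. TEMPO/PhI(OAc)2 oxidises only the primary alcohol of 6 to (4Z)-2-hydroxydec-4-enal F13, whose allylic CH2 is not flanked by a carbonyl group. Wittig reaction with 17 gives methyl (4S,5E)-4-[(tert-butyldimethylsilyl)oxy]-7-{[(4E,8Z)-6-hydroxy-3-oxotetradeca-4,8-dienoyl]oxy}hept-5-enoate F14. MnO2 oxidation of its allylic alcohol gives ene-dione 19, which is then treated with the amine catalyst as in step 9.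

Further compounds
F1 | step 9 | (4R)-4-[(tert-butyldimethylsilyl)oxy]cyclopent-2-en-1-one (commercial) | O=C1C=C[C@H](O[Si](C)(C)C(C)(C)C)C1
F2 | step 9 | (1S,4R)-4-[(tert-butyldimethylsilyl)oxy]-1-[(2Z)-oct-2-en-1-yl]cyclopent-2-en-1-ol | CCCCC/C=C\C[C@@]1(O)C=C[C@H](O[Si](C)(C)C(C)(C)C)C1
F3 | step 9 | (1S,4R)-1-[(2Z)-oct-2-en-1-yl]cyclopent-2-ene-1,4-diol | CCCCC/C=C\C[C@@]1(O)C=C[C@H](O)C1
F4 | step 9 | (4S)-4-hydroxy-4-[(2Z)-oct-2-en-1-yl]cyclopent-2-en-1-one | CCCCC/C=C\C[C@@]1(O)C=CC(=O)C1
F5 | step 9 | (4S)-4-[(2Z)-oct-2-en-1-yl]-4-[(trimethylsilyl)oxy]cyclopent-2-en-1-one | CCCCC/C=C\C[C@@]1(O[Si](C)(C)C)C=CC(=O)C1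
F6 | step 9 | methyl (4S,5E)-7-bromo-4-[(tert-butyldimethylsilyl)oxy]hept-5-enoate | BrC/C=C/[C@H](CCC(=O)OC)O[Si](C)(C)C(C)(C)C
F7 | step 9 | methyl (4S,5E)-4-[(tert-butyldimethylsilyl)oxy]-7-{(1R,2R)-2-[(2Z)-oct-2-en-1-yl]-5-oxo-2-[(trimethylsilyl)oxy]cyclopent-3-en-1-yl}hept-5-enoate | CCCCC/C=C\C[C@@]1(O[Si](C)(C)C)C=CC(=O)[C@@H]1C/C=C/[C@H](CCC(=O)OC)O[Si](C)(C)C(C)(C)C
F8 | step 10 | tert-butyl 3-oxo-4-(triphenyl-λ5-phosphanylidene)butanoate | CC(C)(C)OC(=O)CC(=O)C=P(c1ccccc1)(c1ccccc1)c1ccccc1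
F9 | step 10 | tert-butyl (2R)-2-hydroxy-2-[(2Z)-oct-2-en-1-yl]-5-oxocyclopent-3-ene-1-carboxylate | CCCCC/C=C\C[C@@]1(O)C=CC(=O)C1C(=O)OC(C)(C)C
F10 | step 10 | methyl (4S,5E)-4-[(tert-butyldimethylsilyl)oxy]-7-[(methoxycarbonyl)oxy]hept-5-enoate | COC(=O)OC/C=C/[C@H](CCC(=O)OC)O[Si](C)(C)C(C)(C)C
F11 | step 10 | tert-butyl (2R)-1-[(2E,4S)-4-[(tert-butyldimethylsilyl)oxy]-7-methoxy-7-oxohept-2-en-1-yl]-2-hydroxy-2-[(2Z)-oct-2-en-1-yl]-5-oxocyclopent-3-ene-1-carboxylate | CCCCC/C=C\C[C@@]1(O)C=CC(=O)C1(C/C=C/[C@H](CCC(=O)OC)O[Si](C)(C)C(C)(C)C)C(=O)OC(C)(C)C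
F12 | step 10 | (2R)-1-[(2E,4S)-4-[(tert-butyldimethylsilyl)oxy]-7-methoxy-7-oxohept-2-en-1-yl]-2-hydroxy-2-[(2Z)-oct-2-en-1-yl]-5-oxocyclopent-3-ene-1-carboxylic acid | CCCCC/C=C\C[C@@]1(O)C=CC(=O)C1(C/C=C/[C@H](CCC(=O)OC)O[Si](C)(C)C(C)(C)C)C(O)=O
F13 | step 8 | (4Z)-2-hydroxydec-4-enal | CCCCC/C=C\CC(O)C=O
F14 | step 8 | methyl (4S,5E)-4-[(tert-butyldimethylsilyl)oxy]-7-{[(4E,8Z)-6-hydroxy-3-oxotetradeca-4,8-dienoyl]oxy}hept-5-enoate | CCCCC/C=C\CC(O)/C=C/C(=O)CC(=O)OC/C=C/[C@H](CCC(=O)OC)O[Si](C)(C)C(C)(C)C
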